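Readings and results are calculated for an exercise; the scatter is artificial.

- The unit of our ledger is one Q bound per J charged: L holds one, D two and E 3.

| flask | J | Q | remark | time |
|---|---|---|---|---|
| spring | 0.076 M | 0.152 M (in portions, 4) | the very flask that is asked about, followed so far; portions every 40 min |  |
| dusk | 0.038 M | 0.152 M (in portions, 4) | run made earlier; portions every 40 min |  |
| flask | 0.076 M | 0.152 M (in portions, 4) | the portions of Q follow each other after 40 min, the first at the start | 12 d |

| run | time / d | D / % | E / % | L / % |
|---|---|---|---|---|
| spring | 0.625 | 5 | 30 | 33 |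
| spring | 1.25 | 5 | 44 | 24 |
| spring | 1.67 | 6 | 48 | 30 |
| spring | 2.50 | 6 | 50 | 25 |
| spring | 3.00 | 7 | 53 | 25 |
| spring | 4.00 | 3 | 50 | 25 |
| dusk | 0.625 | 3 | 38 | 26 |
| dusk | 1.04 | 0 | 66 | 22 |
| dusk | 1.67 | 3 | 79 | 11 |
| dusk | 3.00 | 0 | 90 | 4 |
| dusk | 5.00 | 1 | 98 | 0 |
| dusk | 8.00 | 1 | 95 | 0 |

(scatter of a reading: 2 percentage points)

1. at 12 d, what has stopped the reaction, if anything has (Q has run out first / all of J has reacted / it is still moving / forward and back rates have come level)
2. amount of D at 12 d, in percent of the J charged
3. amount of E at 12 d, in percent of the J charged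
4. amount of L at 12 d, in percent of the J charged

- the reaction counts as stopped when no species that holds the J changes by six tenths of a point or more over the second half of the time

- The income comes first. The spring charges give 2.00 Q per J, and this ratio c(Q)/c(J), the mean load, is what each J carries on average once the whole charge of Q is bound.
- Spring's load stands below the 3 that E holds, so in spring Q is the limiting reagent. In the dusk run the load is 4.00, and there E reads 98 % at 5.00 d.
- Now the spending. We replace the late spring curves, from 2.50 d to 4.00 d, by their means, and the bill L + 2 D + 3 E comes to 1.89 Q per J.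
- The books do not close yet. The gap is 11.3 % of the J charged and the scatter of that mean bill is 4.3 percentage points, so the gap stands at 2.63 times its scatter: scatter can hardly cover it, and in the spring run Q is still to be found, free or in a form we do not read.
- Our own reckoning takes the gap as Q still to be bound and pays it in proportion: each mean is scaled by load over bill, which gives E 54.1 %, L 26.5 % and D 5.65 %, with Q out first.
- The forecast says Q has run out first, with D 4 %, E 55 % and L 27 %, holding that “the mixture is effectively static well before 12 d”.

The flask gives Q has run out first, with D 3.20 %, E 51.8 % and L 24.6 %, and 0 % of its Q left.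

    J + Q → L + G (k = 1.00 L mol⁻¹ h⁻¹)
    Q + L → D + G (k = 1.10 L mol⁻¹ h⁻¹)
    Q + D → E + G (k = 6.00 L mol⁻¹ h⁻¹)
    D ⇌ Z (K = 2.10, k = 0.0320 h⁻¹)

Beside these stands Z at 6.72 %, formed from D and so holding two Q. With Z entered, the bill of the flask reaches 2.00 Q per J against the load of 2.00. The neighbouring flask with 0.30 M of J has a load of 0.507 and keeps 0 % of its Q, and its bill, Z entered, comes to 0.507 Q per J.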